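**Retrosynthetic overview**
1. The two primary alcohols are unmasked last. The ten-membered carbocycle (second and last ring) is closed by ring-closing metathesis at C1=C10.
2. The C8 3-methylbutanoate comes from an invertive (Mitsunobu) esterification of the 8-epi alcohol.
3. Key C7–C8 bond: the β-carbon of a 3-(bromomethyl)butenolide is made nucleophilic as an allylchromium (a lactone homoenolate equivalent) and adds to a β,γ-unsaturated aldehyde. This sets C7 and C8 and unveils the exo-methylene group.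
4. The butenolide (first ring) comes from carbonylative lactonization of a Z-iodoallylic alcohol. That alcohol comes from directed hydroalumination–iodination of a propargylic alcohol, itself made by asymmetric alkynylation (C6) of an enal whose C4=C5 geometry is fixed by syn-carbocupration.
5. The aldehyde partner comes from monomethyl itaconate.

Assumption: atom labels C1–C15 follow germacrane numbering (lactone carbonyl C12, ester oxygen on C8), and the five starting materials are taken as catalogue chemicals.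

Step 1
Reactants: 1 tert-butyl(diphenyl)(prop-2-yn-1-yloxy)silane; 2 but-3-en-1-ylmagnesium bromide
Product: 4 (E)-tert-butyl{[2-(iodomethylidene)hex-5-en-1-yl]oxy}diphenylsilane, via alkenylcopper 3 (not isolated)
Conditions: CuBr·SMe2 (1.05 equiv), Et2O/Me2S, −45 to −25 °C; then I2, −40 °C
Reagents that add atoms: iodine, [I][I]
Why: Syn carbocupration of the terminal alkyne by the monovalent butenylcopper reagent puts the butenyl group on the internal carbon and copper on the terminal carbon on the same face, and iodinolysis with retention gives the E iodide whose iodine (the future C6 position) is cis to the chain, which is the ring-cis C4=C5 geometry (Normant carbocupration).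

Step 2
Reactants: 4 (E)-tert-butyl{[2-(iodomethylidene)hex-5-en-1-yl]oxy}diphenylsilane
Product: 6 (2E)-3-{[(tert-butyldiphenylsilyl)oxy]methyl}hepta-2,6-dienal, via alkenyllithium 5 (not isolated)
Conditions: t-BuLi (2 equiv), Et2O, −78 °C; then DMF, −78 to 0 °C
Reagents that add atoms: N,N-dimethylformamide, CN(C)C=O
Why: Iodine–lithium exchange and formylation of the alkenyllithium both proceed with retention of alkene geometry (Bouveault-type formylation).

Step 3
Reactants: 6 (2E)-3-{[(tert-butyldiphenylsilyl)oxy]methyl}hepta-2,6-dienal; 7 tert-butyldimethyl(prop-2-yn-1-yloxy)silane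
Product: 9 (4R,5E)-1-[(tert-butyldimethylsilyl)oxy]-6-{[(tert-butyldiphenylsilyl)oxy]methyl}deca-5,9-dien-2-yn-4-ol, via alkynylzinc 8 (not isolated)
Conditions: Me2Zn (3 equiv), (S,S)-ProPhenol (20 mol %), Ph3PO (40 mol %), toluene, 0 °C
Reagents that add atoms: none
Why: Catalytic asymmetric alkynylation of the aldehyde by the alkynylzinc inside the chiral dinuclear zinc–ProPhenol pocket sets C6 as R by ligand control; the (S,S)/R pairing rests on the usual facial model and the antipodal ligand is used if the sense proves opposite.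

Step 4
Reactants: 9 (4R,5E)-1-[(tert-butyldimethylsilyl)oxy]-6-{[(tert-butyldiphenylsilyl)oxy]methyl}deca-5,9-dien-2-yn-4-ol
Product: 11 (2Z,4R,5E)-1-[(tert-butyldimethylsilyl)oxy]-6-{[(tert-butyldiphenylsilyl)oxy]methyl}-2-iododeca-2,5,9-trien-4-ol, via alkenylalanate 10 (not isolated)
Conditions: NaAlH2(OCH2CH2OMe)2, THF, 0 °C; then I2, −78 °C
Reagents that add atoms: iodine, [I][I]
Why: Hydroxyl-directed trans-hydroalumination delivers hydride to the alkyne carbon next to the carbinol and aluminium to the distal carbon in a five-membered alanate, and iodinolysis with retention gives the Z iodoalkene with iodine cis to the carbinol carbon.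

Step 5
Reactants: 11 (2Z,4R,5E)-1-[(tert-butyldimethylsilyl)oxy]-6-{[(tert-butyldiphenylsilyl)oxy]methyl}-2-iododeca-2,5,9-trien-4-ol
Product: 12 (5R)-3-{[(tert-butyldimethylsilyl)oxy]methyl}-5-[(1E)-2-{[(tert-butyldiphenylsilyl)oxy]methyl}hexa-1,5-dien-1-yl]furan-2(5H)-one
Conditions: PdCl2(PPh3)2 (5 mol %), CO (1 atm), K2CO3, THF, 50 °C
Reagents that add atoms: carbon monoxide, [C-]#[O+]
Why: Zerovalent palladium inserts into the alkenyl carbon–iodine bond, CO inserts, and the cis hydroxyl captures the acylpalladium to close the butenolide (carbonylative lactonization) without touching C6.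

Step 6
Reactants: 12 (5R)-3-{[(tert-butyldimethylsilyl)oxy]methyl}-5-[(1E)-2-{[(tert-butyldiphenylsilyl)oxy]methyl}hexa-1,5-dien-1-yl]furan-2(5H)-one
Product: 13 (5R)-3-(bromomethyl)-5-[(1E)-2-{[(tert-butyldiphenylsilyl)oxy]methyl}hexa-1,5-dien-1-yl]furan-2(5H)-one
Conditions: Ph3PBr2, CH2Cl2, 0 °C to rt
Reagents that add atoms: triphenylphosphine dibromide, BrP(Br)(c1ccccc1)(c1ccccc1)c1ccccc1
Why: Ph3PBr2 converts the primary allylic tert-butyldimethylsilyl ether directly into the bromide through an oxyphosphonium ion, while the bulkier tert-butyldiphenylsilyl ether is inert (silyl ether to bromide exchange).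

Step 7
Reactants: 14 4-methoxy-2-methylidene-4-oxobutanoic acid (monomethyl itaconate)
Product: 15 methyl 3-(hydroxymethyl)but-3-enoate
Conditions: BH3·SMe2, THF, −10 °C to rt; MeOH quench
Reagents that add atoms: none
Why: Borane reduces the free carboxylic acid through its acyloxyborane much faster than it touches the methyl ester (chemoselective borane reduction).

Step 8
Reactants: 15 methyl 3-(hydroxymethyl)but-3-enoate
Product: 16 methyl 3-{[(tert-butyldiphenylsilyl)oxy]methyl}but-3-enoate
Conditions: TBDPSCl, imidazole, CH2Cl2, 0 °C to rt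
Reagents that add atoms: tert-butyl(chloro)diphenylsilane, CC(C)(C)[Si](Cl)(c1ccccc1)c1ccccc1
Why: Imidazole-mediated silylation of the primary allylic alcohol (silyl ether protection).

Step 9
Reactants: 16 methyl 3-{[(tert-butyldiphenylsilyl)oxy]methyl}but-3-enoate
Product: 17 3-{[(tert-butyldiphenylsilyl)oxy]methyl}but-3-enal
Conditions: i-Bu2AlH (1.05 equiv), CH2Cl2, −78 °C; aq. potassium sodium tartrate; used at once
Reagents that add atoms: none
Why: At −78 °C the aluminium hemiacetal from one hydride transfer is stable, so mild work-up releases the β,γ-unsaturated aldehyde without over-reduction or conjugation (ester half-reduction).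

Step 10
Reactants: 13 (5R)-3-(bromomethyl)-5-[(1E)-2-{[(tert-butyldiphenylsilyl)oxy]methyl}hexa-1,5-dien-1-yl]furan-2(5H)-one; 17 3-{[(tert-butyldiphenylsilyl)oxy]methyl}but-3-enal
Product: 19 (4R,5R)-4-[(1S)-3-{[(tert-butyldiphenylsilyl)oxy]methyl}-1-hydroxybut-3-en-1-yl]-5-[(1E)-2-{[(tert-butyldiphenylsilyl)oxy]methyl}hexa-1,5-dien-1-yl]-3-methylideneoxolan-2-one, via allylchromium 18 (not isolated)
Conditions: CrCl2 (3 equiv), THF, 0 °C to rt; aq. NH4Cl
Reagents that add atoms: none
Why: Two-electron reduction of the allylic bromide by CrCl2 turns the normally electrophilic butenolide β-carbon C7 into the nucleophilic end of a trivalent allylchromium (lactone homoenolate equivalent, Nozaki–Hiyama allylation), which attacks the aldehyde through C7 in a chair transition state anti to the C6 side chain (7R, trans lactone) and, with its ring-locked E geometry, gives the anti adduct (8S) while the double bond moves out to the exo-methylene.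

Step 11
Reactants: 19 (4R,5R)-4-[(1S)-3-{[(tert-butyldiphenylsilyl)oxy]methyl}-1-hydroxybut-3-en-1-yl]-5-[(1E)-2-{[(tert-butyldiphenylsilyl)oxy]methyl}hexa-1,5-dien-1-yl]-3-methylideneoxolan-2-one; 20 3-methylbutanoic acid
Product: 21 (1R)-1-[(2R,3R)-2-[(1E)-2-{[(tert-butyldiphenylsilyl)oxy]methyl}hexa-1,5-dien-1-yl]-4-methylidene-5-oxooxolan-3-yl]-3-{[(tert-butyldiphenylsilyl)oxy]methyl}but-3-en-1-yl 3-methylbutanoate
Conditions: PPh3, DIAD, toluene, 0 °C to rt
Reagents that add atoms: none
Why: In the Mitsunobu esterification the carboxylate displaces the C8 oxyphosphonium group by SN2 with clean inversion, so 8S becomes the required 8R ester.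

Step 12
Reactants: 21 (1R)-1-[(2R,3R)-2-[(1E)-2-{[(tert-butyldiphenylsilyl)oxy]methyl}hexa-1,5-dien-1-yl]-4-methylidene-5-oxooxolan-3-yl]-3-{[(tert-butyldiphenylsilyl)oxy]methyl}but-3-en-1-yl 3-methylbutanoate
Product: 22 (3aR,4R,6E,10E,11aR)-6,10-bis{[(tert-butyldiphenylsilyl)oxy]methyl}-3-methylidene-2-oxo-2,3,3a,4,5,8,9,11a-octahydrocyclodeca[b]furan-4-yl 3-methylbutanoate
Conditions: second-generation Grubbs catalyst RuCl2(=CHPh)(PCy3)(H2IMes) (10 mol %), 1,4-benzoquinone (20 mol %), toluene (1 mM), 80 °C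
Reagents that add atoms: none
Why: Ring-closing metathesis joins the terminal vinyl group to the 1,1-disubstituted alkene with loss of ethene, and the ten-membered ring with its trans-fused lactone is expected to favour the ring-cis trisubstituted C1=C10 bond; the electron-poor exo-methylene and the trisubstituted C4=C5 bond react much more slowly.

Step 13
Reactants: 22 (3aR,4R,6E,10E,11aR)-6,10-bis{[(tert-butyldiphenylsilyl)oxy]methyl}-3-methylidene-2-oxo-2,3,3a,4,5,8,9,11a-octahydrocyclodeca[b]furan-4-yl 3-methylbutanoate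
Product: 23 (3aR,4R,6E,10E,11aR)-6,10-bis(hydroxymethyl)-3-methylidene-2-oxo-2,3,3a,4,5,8,9,11a-octahydrocyclodeca[b]furan-4-yl 3-methylbutanoate
Conditions: HF·pyridine, THF/pyridine, 0 °C to rt
Reagents that add atoms: none
Why: Buffered fluoride cleaves both primary silyl ethers and leaves the ester, the lactone and the exo-methylene acceptor untouched (fluoride desilylation).

**Compound list**
1 | tert-butyl(diphenyl)(prop-2-yn-1-yloxy)silane | C#CCO[Si](c1ccccc1)(c1ccccc1)C(C)(C)C | starting material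
2 | but-3-en-1-ylmagnesium bromide (Et2O solution) | C=CCC[Mg]Br | starting material
3 | alkenylcopper, (E)-[2-{[(tert-butyldiphenylsilyl)oxy]methyl}hexa-1,5-dien-1-yl]copper | [Cu]/C=C(/CO[Si](c1ccccc1)(c1ccccc1)C(C)(C)C)CCC=C | intermediate
4 | (E)-tert-butyl{[2-(iodomethylidene)hex-5-en-1-yl]oxy}diphenylsilane | I/C=C(/CO[Si](c1ccccc1)(c1ccccc1)C(C)(C)C)CCC=C | intermediate
5 | alkenyllithium, (E)-[2-{[(tert-butyldiphenylsilyl)oxy]methyl}hexa-1,5-dien-1-yl]lithium | [Li]/C=C(/CO[Si](c1ccccc1)(c1ccccc1)C(C)(C)C)CCC=C | intermediate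
6 | (2E)-3-{[(tert-butyldiphenylsilyl)oxy]methyl}hepta-2,6-dienal | O=C/C=C(/CO[Si](c1ccccc1)(c1ccccc1)C(C)(C)C)CCC=C | intermediate
7 | tert-butyldimethyl(prop-2-yn-1-yloxy)silane | C#CCO[Si](C)(C)C(C)(C)C | starting material
8 | alkynylzinc, methyl{3-[(tert-butyldimethylsilyl)oxy]prop-1-yn-1-yl}zinc | C[Zn]C#CCO[Si](C)(C)C(C)(C)C | intermediate
9 | (4R,5E)-1-[(tert-butyldimethylsilyl)oxy]-6-{[(tert-butyldiphenylsilyl)oxy]methyl}deca-5,9-dien-2-yn-4-ol | O[C@@H](C#CCO[Si](C)(C)C(C)(C)C)/C=C(/CO[Si](c1ccccc1)(c1ccccc1)C(C)(C)C)CCC=C | intermediate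
10 | alkenylalanate, cyclic sodium alanate of 9 (five-membered O–Al–C ring, Al on the alkyne carbon distal to the carbinol, new H trans to Al) | [Na+].COCCO[Al-]1(OCCOC)O[C@H](/C=C(/CO[Si](c2ccccc2)(c2ccccc2)C(C)(C)C)CCC=C)C=C1CO[Si](C)(C)C(C)(C)C | intermediate
11 | (2Z,4R,5E)-1-[(tert-butyldimethylsilyl)oxy]-6-{[(tert-butyldiphenylsilyl)oxy]methyl}-2-iododeca-2,5,9-trien-4-ol | O[C@@H](/C=C(\I)CO[Si](C)(C)C(C)(C)C)/C=C(/CO[Si](c1ccccc1)(c1ccccc1)C(C)(C)C)CCC=C | intermediate
12 | (5R)-3-{[(tert-butyldimethylsilyl)oxy]methyl}-5-[(1E)-2-{[(tert-butyldiphenylsilyl)oxy]methyl}hexa-1,5-dien-1-yl]furan-2(5H)-one | O=C1O[C@H](/C=C(/CO[Si](c2ccccc2)(c2ccccc2)C(C)(C)C)CCC=C)C=C1CO[Si](C)(C)C(C)(C)C | intermediate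
13 | (5R)-3-(bromomethyl)-5-[(1E)-2-{[(tert-butyldiphenylsilyl)oxy]methyl}hexa-1,5-dien-1-yl]furan-2(5H)-one | O=C1O[C@H](/C=C(/CO[Si](c2ccccc2)(c2ccccc2)C(C)(C)C)CCC=C)C=C1CBr | intermediate
14 | 4-methoxy-2-methylidene-4-oxobutanoic acid (monomethyl itaconate) | C=C(CC(=O)OC)C(=O)O | starting material
15 | methyl 3-(hydroxymethyl)but-3-enoate | C=C(CO)CC(=O)OC | intermediate
16 | methyl 3-{[(tert-butyldiphenylsilyl)oxy]methyl}but-3-enoate | C=C(CO[Si](c1ccccc1)(c1ccccc1)C(C)(C)C)CC(=O)OC | intermediate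
17 | 3-{[(tert-butyldiphenylsilyl)oxy]methyl}but-3-enal | C=C(CO[Si](c1ccccc1)(c1ccccc1)C(C)(C)C)CC=O | intermediate
18 | allylchromium, dichloro{[(5R)-5-[(1E)-2-{[(tert-butyldiphenylsilyl)oxy]methyl}hexa-1,5-dien-1-yl]-2-oxo-2,5-dihydrofuran-3-yl]methyl}chromium | O=C1O[C@H](/C=C(/CO[Si](c2ccccc2)(c2ccccc2)C(C)(C)C)CCC=C)C=C1C[Cr](Cl)Cl | intermediate
19 | (4R,5R)-4-[(1S)-3-{[(tert-butyldiphenylsilyl)oxy]methyl}-1-hydroxybut-3-en-1-yl]-5-[(1E)-2-{[(tert-butyldiphenylsilyl)oxy]methyl}hexa-1,5-dien-1-yl]-3-methylideneoxolan-2-one | C=C1C(=O)O[C@H](/C=C(/CO[Si](c2ccccc2)(c2ccccc2)C(C)(C)C)CCC=C)[C@H]1[C@@H](O)CC(=C)CO[Si](c1ccccc1)(c1ccccc1)C(C)(C)C | intermediate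
20 | 3-methylbutanoic acid (isovaleric acid) | CC(C)CC(=O)O | starting material
21 | (1R)-1-[(2R,3R)-2-[(1E)-2-{[(tert-butyldiphenylsilyl)oxy]methyl}hexa-1,5-dien-1-yl]-4-methylidene-5-oxooxolan-3-yl]-3-{[(tert-butyldiphenylsilyl)oxy]methyl}but-3-en-1-yl 3-methylbutanoate | C=C1C(=O)O[C@H](/C=C(/CO[Si](c2ccccc2)(c2ccccc2)C(C)(C)C)CCC=C)[C@H]1[C@H](OC(=O)CC(C)C)CC(=C)CO[Si](c1ccccc1)(c1ccccc1)C(C)(C)C | intermediate
22 | (3aR,4R,6E,10E,11aR)-6,10-bis{[(tert-butyldiphenylsilyl)oxy]methyl}-3-methylidene-2-oxo-2,3,3a,4,5,8,9,11a-octahydrocyclodeca[b]furan-4-yl 3-methylbutanoate | C=C1C(=O)O[C@@H]2/C=C(/CO[Si](c3ccccc3)(c3ccccc3)C(C)(C)C)CC/C=C(/CO[Si](c3ccccc3)(c3ccccc3)C(C)(C)C)C[C@@H](OC(=O)CC(C)C)[C@@H]12 | intermediate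
23 | (3aR,4R,6E,10E,11aR)-6,10-bis(hydroxymethyl)-3-methylidene-2-oxo-2,3,3a,4,5,8,9,11a-octahydrocyclodeca[b]furan-4-yl 3-methylbutanoate | C=C1C(=O)O[C@@H]2/C=C(/CO)CC/C=C(/CO)C[C@@H](OC(=O)CC(C)C)[C@@H]12 | target

**Totals**
Total step count: 13. Longest linear sequence: 10 steps (steps 1–6 and 10–13); steps 7–9 make the aldehyde branch.

**Steps most likely to fail**

Step 10 (chromium allylation). The aldehyde 17 can slip into conjugation, and the anti sense at C8 rests on a closed chair transition state that has not been shown for a 5-substituted reagent of this kind. The fallback sets out from 13. Coupling with (Bu3Sn)2 under Pd2(dba)3 catalysis gives the allylstannane F1. Addition of F1 to 17 with BF3·OEt2 in CH2Cl2 at −78 °C runs through an open antiperiplanar transition state, still anti to the C6 side chain, and should give the syn adduct, the (8R)-alcohol F2 (C8 epimer of 19). Acylation of F2 with 3-methylbutanoic anhydride and DMAP, with retention, comes back to the route at 21, so no inversion is needed.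

Step 11 (Mitsunobu inversion). The C8 carbinol is flanked by a branched carbon and has allylic β-hydrogens, so elimination or ester formation with retention can compete. The fallback sets out from 19. MsCl and Et3N in CH2Cl2 at −20 °C give the mesylate F3. SN2 displacement with caesium 3-methylbutanoate (from 20 and Cs2CO3, with 18-crown-6 in toluene at 80 °C) inverts C8 and comes back to the route at 21.

Step 12 (ring-closing metathesis). Closing a ten-membered carbocycle onto a hindered 1,1-disubstituted alkene may give oligomers or some of the ring-trans C1=C10 isomer. The fallback sets out from 19 and closes the ring before the ester is in place. The free homoallylic hydroxyl can guide the ruthenium alkylidene to the neighbouring 1,1-disubstituted alkene, and C8 is less crowded without the acyl group. Metathesis under the conditions of step 12 gives the macrocyclic alcohol F4. Mitsunobu esterification of F4 with 20 (PPh3, DIAD) then inverts C8 on the ring and comes back to the route at 22.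

**Further compounds**
F1 | step 10 | (5R)-5-[(1E)-2-{[(tert-butyldiphenylsilyl)oxy]methyl}hexa-1,5-dien-1-yl]-3-[(tributylstannyl)methyl]furan-2(5H)-one | O=C1O[C@H](/C=C(/CO[Si](c2ccccc2)(c2ccccc2)C(C)(C)C)CCC=C)C=C1C[Sn](CCCC)(CCCC)CCCC
F2 | step 10 | (4R,5R)-4-[(1R)-3-{[(tert-butyldiphenylsilyl)oxy]methyl}-1-hydroxybut-3-en-1-yl]-5-[(1E)-2-{[(tert-butyldiphenylsilyl)oxy]methyl}hexa-1,5-dien-1-yl]-3-methylideneoxolan-2-one | C=C1C(=O)O[C@H](/C=C(/CO[Si](c2ccccc2)(c2ccccc2)C(C)(C)C)CCC=C)[C@H]1[C@H](O)CC(=C)CO[Si](c1ccccc1)(c1ccccc1)C(C)(C)C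
F3 | step 11 | methanesulfonate of 19 at the C8 hydroxyl (all configurations as in 19) | C=C1C(=O)O[C@H](/C=C(/CO[Si](c2ccccc2)(c2ccccc2)C(C)(C)C)CCC=C)[C@H]1[C@@H](OS(C)(=O)=O)CC(=C)CO[Si](c1ccccc1)(c1ccccc1)C(C)(C)C
F4 | step 12 | (3aR,4S,6E,10E,11aR)-6,10-bis{[(tert-butyldiphenylsilyl)oxy]methyl}-4-hydroxy-3-methylidene-3a,4,5,8,9,11a-hexahydrocyclodeca[b]furan-2(3H)-one | C=C1C(=O)O[C@@H]2/C=C(/CO[Si](c3ccccc3)(c3ccccc3)C(C)(C)C)CC/C=C(/CO[Si](c3ccccc3)(c3ccccc3)C(C)(C)C)C[C@H](O)[C@@H]12
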